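**Plan**
1. Retrosynthesis (locants of the heptadecapentaenyl chain: C2 sits on the oxanone, C17 on the oxazole): cut C6–C7 first; then, on the aldehyde side, C8–C9 (Claisen), C10–C11 (aldol) and the three C=C (Wittig); on the other side, C4–C5 (sp2–sp coupling), C3=C4 (olefination), chain-C2–ring-C2 (aldol) and the ring O1–C6(=O) bond.
2. Enabling feature: C7(OH)–C6(CH3)=C5H–C4H=C3H, a carbinol on a methyl-bearing (E)-alkene conjugated to a second (E)-alkene. This is the product pattern of syn H/C7 addition across the C5≡C6 alkyne of a methyl-capped 1,3-enyne, with the C3=C4 alkene fixing the regiochemistry.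
3. Ring C4 of the oxan-2-one carries three CH2 arms (acetic acid; ring C5–C6(=O); ring C3–C2–O), so it maps onto C3-symmetric methanetriacetic acid. One arm is reduced; the other two stay equal until the ring-C2 hydroxyl selects one.
4. Forward: oxazole aldehyde → trienal (three Wittig steps) → syn-aldol → malonate extension → anti-reduction → aldehyde. Triacid → mono-aldehyde → syn-aldol → vinyl iodide → enyne → oxanone (the only ring made; the oxazole is bought). Then nickel coupling and global desilylation.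
5. Stereochemistry: C10/C11 and chain-C2/ring-C2 from syn-aldols with (R)- and (S)-4-benzylthiazolidinethione; C9 from C11 by 1,3-anti directed reduction; ring C4 from ring C2 by equilibrating arm-selective lactonization; C7 from a chiral phosphine on nickel; E-alkenes from Wittig, Takai and syn-addition.

Key step: step 18

Assumption: the sense of induction of neomenthyldiphenylphosphine in enyne–aldehyde couplings is taken from its aryl-alkyne couplings; "(+)-NMDPP" below stands for the antipode that is matched with the left-hand aldehyde, to be confirmed on a model aldehyde.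

**Step 1**
Reactants: 1 2-methyl-1,3-oxazole-4-carbaldehyde; 2 2-(triphenylphosphoranylidene)propanal
Product: 3 (2E)-2-methyl-3-(2-methyl-1,3-oxazol-4-yl)prop-2-enal
Conditions: PhMe, 90 °C
Reagents that add atoms: 2, 2-(triphenylphosphoranylidene)propanal, CC(C=O)=P(c1ccccc1)(c1ccccc1)c1ccccc1
Why: Wittig olefination with a stabilized α-methyl ylide; reversible oxaphosphetane formation should place the oxazole trans to the formyl group and give the (E)-trisubstituted enal.

**Step 2**
Reactants: 3 (2E)-2-methyl-3-(2-methyl-1,3-oxazol-4-yl)prop-2-enal; 4 (1,3-dioxolan-2-ylmethyl)triphenylphosphonium bromide; 5 water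
Product: 7 (2E,4E)-4-methyl-5-(2-methyl-1,3-oxazol-4-yl)penta-2,4-dienal, via dienyl dioxolane 6 (not isolated)
Conditions: KOt-Bu, THF, 0 °C → rt; then 1 M HCl, THF, rt
Reagents that add atoms: 4, (1,3-dioxolan-2-ylmethyl)triphenylphosphonium bromide, [Br-].C1COC(C[P+](c2ccccc2)(c2ccccc2)c2ccccc2)O1; 5, water, O
Why: Wittig two-carbon vinylogation with the acetal-masked formylmethylene ylide, so no free aldehyde exists to over-homologate; aqueous acid then cleaves the dioxolane and should equilibrate the new disubstituted C=C of the conjugated dienal to E.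

**Step 3**
Reactants: 7 (2E,4E)-4-methyl-5-(2-methyl-1,3-oxazol-4-yl)penta-2,4-dienal; 2 2-(triphenylphosphoranylidene)propanal
Product: 8 (2E,4E,6E)-2,6-dimethyl-7-(2-methyl-1,3-oxazol-4-yl)hepta-2,4,6-trienal
Conditions: PhMe, 90 °C
Reagents that add atoms: 2, 2-(triphenylphosphoranylidene)propanal, CC(C=O)=P(c1ccccc1)(c1ccccc1)c1ccccc1
Why: second stabilized-ylide Wittig olefination, E-selective as in step 1 and self-limiting because the α-branched trienal product is less electrophilic than the dienal.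

**Step 4**
Reactants: 9 (4R)-4-benzyl-1,3-thiazolidine-2-thione; 10 propanoyl chloride
Product: 11 (4R)-4-benzyl-3-propanoyl-1,3-thiazolidine-2-thione
Conditions: Et3N, DMAP (cat.), CH2Cl2, 0 °C → rt
Reagents that add atoms: 10, propanoyl chloride, CCC(Cl)=O
Why: N-acylation of the thiazolidinethione with an acid chloride under amine base and DMAP catalysis.

**Step 5**
Reactants: 11 (4R)-4-benzyl-3-propanoyl-1,3-thiazolidine-2-thione; 8 (2E,4E,6E)-2,6-dimethyl-7-(2-methyl-1,3-oxazol-4-yl)hepta-2,4,6-trienal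
Product: 12 (2R,3R,4E,6E,8E)-1-[(4R)-4-benzyl-2-sulfanylidene-1,3-thiazolidin-3-yl]-3-hydroxy-2,4,8-trimethyl-9-(2-methyl-1,3-oxazol-4-yl)nona-4,6,8-trien-1-one
Conditions: TiCl4 (1.05 equiv), i-Pr2NEt (1.1 equiv), NMP (1 equiv), CH2Cl2, 0 °C; then 8, −78 → −40 °C
Reagents that add atoms: none
Why: titanium(IV) (Z)-enolate aldol addition of an N-propanoylthiazolidinethione through a closed Zimmerman–Traxler chair ("Evans-syn" mode, NMP keeping the auxiliary thiocarbonyl off titanium); the (R)-benzyl group shields one enolate face, so the 2,3-syn (2R,3R) adduct should form by 1,2-addition to the trienal.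

**Step 6**
Reactants: 12 the aldol adduct; 13 potassium ethyl malonate
Product: 14 ethyl (4R,5R,6E,8E,10E)-5-hydroxy-4,6,10-trimethyl-11-(2-methyl-1,3-oxazol-4-yl)-3-oxoundeca-6,8,10-trienoate
Conditions: MgCl2, imidazole, THF, rt
Reagents that add atoms: 13, potassium ethyl malonate, CCOC(=O)CC(=O)[O-].[K+]
Why: decarboxylative Claisen condensation in which imidazole takes the acyl group from the activated thioimide and the magnesium enolate of the malonate half-ester is C-acylated and loses CO2; the near-neutral medium should leave the free β-hydroxyl and the α-methyl stereocenter untouched.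

**Step 7**
Reactants: 14 the δ-hydroxy-β-keto ester
Product: 15 ethyl (3S,4S,5R,6E,8E,10E)-3,5-dihydroxy-4,6,10-trimethyl-11-(2-methyl-1,3-oxazol-4-yl)undeca-6,8,10-trienoate
Conditions: Me4NBH(OAc)3, MeCN/AcOH (1:1), −30 °C
Reagents that add atoms: none
Why: Evans–Saksena reduction, in which the C5 hydroxyl exchanges onto boron and hydride is delivered intramolecularly through a chair transition state, should give the 1,3-anti diol and so set C3 as S from C5.

**Step 8**
Reactants: 15 the anti-diol ester; 16 triethylsilyl trifluoromethanesulfonate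
Product: 17 ethyl (3S,4S,5R,6E,8E,10E)-4,6,10-trimethyl-11-(2-methyl-1,3-oxazol-4-yl)-3,5-bis[(triethylsilyl)oxy]undeca-6,8,10-trienoate
Conditions: TESOTf, 2,6-lutidine, CH2Cl2, −78 °C
Reagents that add atoms: 16, triethylsilyl trifluoromethanesulfonate, CC[Si](CC)(CC)OS(=O)(=O)C(F)(F)F
Why: silylation of both secondary hydroxyls with a silyl triflate and a hindered base, run cold and promptly so that neither δ-lactonization nor ionization of the trienylic C5–O bond competes.

**Step 9**
Reactants: 17 the bis-silyl ether ester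
Product: 18 (3S,4S,5R,6E,8E,10E)-4,6,10-trimethyl-11-(2-methyl-1,3-oxazol-4-yl)-3,5-bis[(triethylsilyl)oxy]undeca-6,8,10-trienal
Conditions: DIBAL-H (1.1 equiv), CH2Cl2, −78 °C; Rochelle salt work-up
Reagents that add atoms: none
Why: partial ester reduction with DIBAL-H; the aluminium hemiacetal is stable at −78 °C and collapses to the aldehyde only on work-up.

**Step 10**
Reactants: 19 methanetriacetic acid [3-(carboxymethyl)pentanedioic acid]; 20 2-(trimethylsilyl)ethanol
Product: 21 tris[2-(trimethylsilyl)ethyl] methanetriacetate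
Conditions: EDC·HCl, DMAP, CH2Cl2/DMF, 0 °C → rt
Reagents that add atoms: 20, 2-(trimethylsilyl)ethanol, C[Si](C)(C)CCO
Why: threefold Steglich (carbodiimide/DMAP) esterification.

**Step 11**
Reactants: 21 tris[2-(trimethylsilyl)ethyl] methanetriacetate
Product: 22 bis[2-(trimethylsilyl)ethyl] 3-(2-oxoethyl)pentanedioate
Conditions: DIBAL-H (0.9 equiv), PhMe, −78 °C; Rochelle salt work-up; recovered 21 is returned to the step
Reagents that add atoms: none
Why: DIBAL-H partial reduction of one of three homotopic ester arms; the aluminium hemiacetal persists at −78 °C, so with sub-stoichiometric hydride the mono-aldehyde should be the main (statistically governed) product.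

**Step 12**
Reactants: 23 (4S)-4-benzyl-1,3-thiazolidine-2-thione; 10 propanoyl chloride
Product: 24 (4S)-4-benzyl-3-propanoyl-1,3-thiazolidine-2-thione
Conditions: Et3N, DMAP (cat.), CH2Cl2, 0 °C → rt
Reagents that add atoms: 10, propanoyl chloride, CCC(Cl)=O
Why: N-acylation as in step 4.

**Step 13**
Reactants: 24 (4S)-4-benzyl-3-propanoyl-1,3-thiazolidine-2-thione; 22 bis[2-(trimethylsilyl)ethyl] 3-(2-oxoethyl)pentanedioate
Product: 25 bis[2-(trimethylsilyl)ethyl] 3-[(2R,3S)-4-[(4S)-4-benzyl-2-sulfanylidene-1,3-thiazolidin-3-yl]-2-hydroxy-3-methyl-4-oxobutyl]pentanedioate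
Conditions: TiCl4 (1.05 equiv), i-Pr2NEt (1.1 equiv), NMP (1 equiv), CH2Cl2, 0 °C; then 22, −78 °C
Reagents that add atoms: none
Why: titanium enolate thiazolidinethione aldol as in step 5; the (S)-auxiliary should give the (2S,3R)-syn acyl unit through the Zimmerman–Traxler chair, which sets the chain-C2 methyl and ring-C2 oxygen centers of the target, while the ester arms are inert to the enolate.

**Step 14**
Reactants: 25 the aldol adduct
Product: 26 bis[2-(trimethylsilyl)ethyl] 3-[(2R,3S)-2-hydroxy-3-methyl-4-oxobutyl]pentanedioate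
Conditions: DIBAL-H (2.2 equiv), CH2Cl2, −78 °C, short contact; Rochelle salt work-up
Reagents that add atoms: none
Why: the thiocarbonyl-activated imide is reduced by DIBAL-H far faster than the two ester arms (the first equivalent is taken by the hydroxyl), so the aldehyde should form directly with release of the auxiliary.

**Step 15**
Reactants: 26 the β-hydroxy aldehyde; 27 iodoform
Product: 28 bis[2-(trimethylsilyl)ethyl] 3-[(2R,3R,4E)-2-hydroxy-5-iodo-3-methylpent-4-en-1-yl]pentanedioate
Conditions: CrCl2, CHI3, THF/dioxane, 0 °C → rt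
Reagents that add atoms: 27, iodoform, IC(I)I
Why: Takai olefination, in which the geminal dichromium species from iodoform adds to the aldehyde and anti-eliminates to the (E)-vinyl iodide; the non-basic conditions should avoid epimerization at the α-methyl center and retro-aldol cleavage, and they tolerate the free hydroxyl.

**Step 16**
Reactants: 28 the (E)-vinyl iodide; 29 propyne
Product: 30 bis[2-(trimethylsilyl)ethyl] 3-[(2R,3R,4E)-2-hydroxy-3-methyloct-4-en-6-yn-1-yl]pentanedioate
Conditions: Pd(PPh3)2Cl2 (5 mol %), CuI (10 mol %), i-Pr2NH, THF, rt, propyne in excess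
Reagents that add atoms: 29, propyne, CC#C
Why: Sonogashira coupling of the vinyl iodide with propyne, with retention of the E geometry.

**Step 17**
Reactants: 30 the enyne hydroxy diester
Product: 31 2-(trimethylsilyl)ethyl 2-[(2R,4S)-2-[(2R,3E)-hept-3-en-5-yn-2-yl]-6-oxooxan-4-yl]acetate
Conditions: CSA (10 mol %), 2-(trimethylsilyl)ethanol (1 equiv, shuttle), PhMe, 60 °C; then removal of volatiles
Reagents that add atoms: none
Why: acid-catalysed lactonization under transesterification equilibrium (6-exo-trig acyl substitution), in which the hydroxyl can close on either of two diastereotopic ester arms; closure that leaves the remaining arm and the enynyl chain both equatorial (2,4-cis on the oxane) is preferred in the chair-like tetrahedral intermediate and in the product, and the trans epimer is reopened by the silyl ethanol and funnelled to the cis-lactone, so ring C4 should be set from ring C2.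

**Step 18**
Reactants: 18 the bis-silyloxy trienal; 31 the enyne lactone (1.3 equiv)
Product: 32 2-(trimethylsilyl)ethyl 2-[(2R,4S)-2-[(2R,3E,5E,7R,9S,10S,11R,12E,14E,16E)-7-hydroxy-6,10,12,16-tetramethyl-17-(2-methyl-1,3-oxazol-4-yl)-9,11-bis[(triethylsilyl)oxy]heptadeca-3,5,12,14,16-pentaen-2-yl]-6-oxooxan-4-yl]acetate
Conditions: Ni(cod)2 (15 mol %), (+)-NMDPP (30 mol %), Et3B (2.5 equiv), EtOAc/DMI (1:1), degassed, −25 → 0 °C; aq. NaHCO3 work-up
Reagents that add atoms: none
Why: Ni(0)–phosphine binds the C5≡C6 alkyne of 31 (with the conjugated C3=C4 alkene as a second anchor) and the aldehyde of 18, and oxidative cyclization gives an oxanickelacyclopentene with the new C6–C7 bond at the methyl-bearing alkyne carbon; ethyl transfer from Et3B to nickel (boron takes the alkoxide), β-hydride elimination (ethene) and C–H reductive elimination then add H and C7 syn across the alkyne, which is the (5E)-trisubstituted alkene. The closest known reaction type is the nickel-catalysed, alkene-directed reductive coupling of 1,3-enynes with aldehydes using Et3B, together with its chiral-monophosphine (NMDPP) variant for alkyne–aldehyde couplings. No ring is closed. The only new stereocenter, C7, is set in the oxidative cyclization by the chiral phosphine on nickel (reagent control), which has to overrule the weak 1,3-anti preference of the β-silyloxy aldehyde because the target needs the 7,9-syn relationship. The step needs regioselectivity (secured by alkene coordination, which places nickel on C5 next to the diene, and by the small methyl group on C6), site selectivity for the alkyne over the triene (its C=C bonds are trisubstituted or internal, hence poor ligands for nickel, and cannot reach the aldehyde through a small ring) and inertness of lactone, ester, silyl ethers and oxazole, which Ni(0)/Et3B in ethyl acetate should leave alone.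

**Step 19**
Reactants: 32 the coupled product
Product: 33 2-[(2R,4S)-2-[(2R,3E,5E,7R,9S,10S,11R,12E,14E,16E)-7,9,11-trihydroxy-6,10,12,16-tetramethyl-17-(2-methyl-1,3-oxazol-4-yl)heptadeca-3,5,12,14,16-pentaen-2-yl]-6-oxooxan-4-yl]acetic acid
Conditions: TASF (excess), DMF, 0 °C → rt; pH 6 phosphate buffer work-up
Reagents that add atoms: none
Why: fluoride-mediated global desilylation, which cleaves both triethylsilyl ethers and fragments the 2-(trimethylsilyl)ethyl ester (β-elimination to ethene and carboxylate) in one operation; the anhydrous, weakly basic fluoride source and buffered work-up should spare the oxanone and the allylic alcohols.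

**Compound list**
1 | 2-methyl-1,3-oxazole-4-carbaldehyde | O=Cc1coc(C)n1 | starting material
2 | 2-(triphenylphosphoranylidene)propanal | CC(C=O)=P(c1ccccc1)(c1ccccc1)c1ccccc1 | starting material
3 | (2E)-2-methyl-3-(2-methyl-1,3-oxazol-4-yl)prop-2-enal | O=C/C(C)=C/c1coc(C)n1 | intermediate
4 | (1,3-dioxolan-2-ylmethyl)triphenylphosphonium bromide | [Br-].C1COC(C[P+](c2ccccc2)(c2ccccc2)c2ccccc2)O1 | starting material
5 | water | O | starting material
6 | 4-[(1E)-4-(1,3-dioxolan-2-yl)-2-methylbuta-1,3-dien-1-yl]-2-methyl-1,3-oxazole (dienyl dioxolane, 3E/3Z mixture) | Cc1nc(/C=C(\C)C=CC2OCCO2)co1 | intermediate (not isolated)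
7 | (2E,4E)-4-methyl-5-(2-methyl-1,3-oxazol-4-yl)penta-2,4-dienal | O=C/C=C/C(C)=C/c1coc(C)n1 | intermediate
8 | (2E,4E,6E)-2,6-dimethyl-7-(2-methyl-1,3-oxazol-4-yl)hepta-2,4,6-trienal | CC(/C=C/C=C(\C)C=O)=C\c1coc(C)n1 | intermediate
9 | (4R)-4-benzyl-1,3-thiazolidine-2-thione | S=C1N[C@H](Cc2ccccc2)CS1 | starting material
10 | propanoyl chloride | CCC(Cl)=O | starting material
11 | (4R)-4-benzyl-3-propanoyl-1,3-thiazolidine-2-thione | CCC(=O)N1[C@H](Cc2ccccc2)CSC1=S | intermediate
12 | (2R,3R,4E,6E,8E)-1-[(4R)-4-benzyl-2-sulfanylidene-1,3-thiazolidin-3-yl]-3-hydroxy-2,4,8-trimethyl-9-(2-methyl-1,3-oxazol-4-yl)nona-4,6,8-trien-1-one | CC(/C=C/C=C(\C)[C@H](O)[C@@H](C)C(=O)N1[C@H](Cc2ccccc2)CSC1=S)=C\c1coc(C)n1 | intermediate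
13 | potassium ethyl malonate | CCOC(=O)CC(=O)[O-].[K+] | starting material
14 | ethyl (4R,5R,6E,8E,10E)-5-hydroxy-4,6,10-trimethyl-11-(2-methyl-1,3-oxazol-4-yl)-3-oxoundeca-6,8,10-trienoate | CC(/C=C/C=C(\C)[C@H](O)[C@@H](C)C(=O)CC(=O)OCC)=C\c1coc(C)n1 | intermediate
15 | ethyl (3S,4S,5R,6E,8E,10E)-3,5-dihydroxy-4,6,10-trimethyl-11-(2-methyl-1,3-oxazol-4-yl)undeca-6,8,10-trienoate | CC(/C=C/C=C(\C)[C@H](O)[C@@H](C)[C@@H](O)CC(=O)OCC)=C\c1coc(C)n1 | intermediate
16 | triethylsilyl trifluoromethanesulfonate | CC[Si](CC)(CC)OS(=O)(=O)C(F)(F)F | starting material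
17 | ethyl (3S,4S,5R,6E,8E,10E)-4,6,10-trimethyl-11-(2-methyl-1,3-oxazol-4-yl)-3,5-bis[(triethylsilyl)oxy]undeca-6,8,10-trienoate | CC(/C=C/C=C(\C)[C@H](O[Si](CC)(CC)CC)[C@@H](C)[C@@H](O[Si](CC)(CC)CC)CC(=O)OCC)=C\c1coc(C)n1 | intermediate
18 | (3S,4S,5R,6E,8E,10E)-4,6,10-trimethyl-11-(2-methyl-1,3-oxazol-4-yl)-3,5-bis[(triethylsilyl)oxy]undeca-6,8,10-trienal | CC(/C=C/C=C(\C)[C@H](O[Si](CC)(CC)CC)[C@@H](C)[C@@H](O[Si](CC)(CC)CC)CC=O)=C\c1coc(C)n1 | intermediate
19 | methanetriacetic acid [3-(carboxymethyl)pentanedioic acid] | OC(=O)CC(CC(=O)O)CC(=O)O | starting material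
20 | 2-(trimethylsilyl)ethanol | C[Si](C)(C)CCO | starting material
21 | tris[2-(trimethylsilyl)ethyl] methanetriacetate | C[Si](C)(C)CCOC(=O)CC(CC(=O)OCC[Si](C)(C)C)CC(=O)OCC[Si](C)(C)C | intermediate
22 | bis[2-(trimethylsilyl)ethyl] 3-(2-oxoethyl)pentanedioate | O=CCC(CC(=O)OCC[Si](C)(C)C)CC(=O)OCC[Si](C)(C)C | intermediate
23 | (4S)-4-benzyl-1,3-thiazolidine-2-thione | S=C1N[C@@H](Cc2ccccc2)CS1 | starting material
24 | (4S)-4-benzyl-3-propanoyl-1,3-thiazolidine-2-thione | CCC(=O)N1[C@@H](Cc2ccccc2)CSC1=S | intermediate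
25 | bis[2-(trimethylsilyl)ethyl] 3-[(2R,3S)-4-[(4S)-4-benzyl-2-sulfanylidene-1,3-thiazolidin-3-yl]-2-hydroxy-3-methyl-4-oxobutyl]pentanedioate | S=C1SC[C@H](Cc2ccccc2)N1C(=O)[C@@H](C)[C@H](O)CC(CC(=O)OCC[Si](C)(C)C)CC(=O)OCC[Si](C)(C)C | intermediate
26 | bis[2-(trimethylsilyl)ethyl] 3-[(2R,3S)-2-hydroxy-3-methyl-4-oxobutyl]pentanedioate | O=C[C@@H](C)[C@H](O)CC(CC(=O)OCC[Si](C)(C)C)CC(=O)OCC[Si](C)(C)C | intermediate
27 | iodoform | IC(I)I | starting material
28 | bis[2-(trimethylsilyl)ethyl] 3-[(2R,3R,4E)-2-hydroxy-5-iodo-3-methylpent-4-en-1-yl]pentanedioate | I/C=C/[C@@H](C)[C@H](O)CC(CC(=O)OCC[Si](C)(C)C)CC(=O)OCC[Si](C)(C)C | intermediate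
29 | propyne | CC#C | starting material
30 | bis[2-(trimethylsilyl)ethyl] 3-[(2R,3R,4E)-2-hydroxy-3-methyloct-4-en-6-yn-1-yl]pentanedioate | CC#C/C=C/[C@@H](C)[C@H](O)CC(CC(=O)OCC[Si](C)(C)C)CC(=O)OCC[Si](C)(C)C | intermediate
31 | 2-(trimethylsilyl)ethyl 2-[(2R,4S)-2-[(2R,3E)-hept-3-en-5-yn-2-yl]-6-oxooxan-4-yl]acetate | CC#C/C=C/[C@@H](C)[C@H]1C[C@@H](CC(=O)OCC[Si](C)(C)C)CC(=O)O1 | intermediate
32 | 2-(trimethylsilyl)ethyl 2-[(2R,4S)-2-[(2R,3E,5E,7R,9S,10S,11R,12E,14E,16E)-7-hydroxy-6,10,12,16-tetramethyl-17-(2-methyl-1,3-oxazol-4-yl)-9,11-bis[(triethylsilyl)oxy]heptadeca-3,5,12,14,16-pentaen-2-yl]-6-oxooxan-4-yl]acetate | CC(/C=C/C=C(\C)[C@H](O[Si](CC)(CC)CC)[C@@H](C)[C@@H](O[Si](CC)(CC)CC)C[C@@H](O)/C(C)=C/C=C/[C@@H](C)[C@H]1C[C@@H](CC(=O)OCC[Si](C)(C)C)CC(=O)O1)=C\c1coc(C)n1 | intermediate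
33 | 2-[(2R,4S)-2-[(2R,3E,5E,7R,9S,10S,11R,12E,14E,16E)-7,9,11-trihydroxy-6,10,12,16-tetramethyl-17-(2-methyl-1,3-oxazol-4-yl)heptadeca-3,5,12,14,16-pentaen-2-yl]-6-oxooxan-4-yl]acetic acid | CC(/C=C/C=C(\C)[C@H](O)[C@@H](C)[C@@H](O)C[C@@H](O)/C(C)=C/C=C/[C@@H](C)[C@H]1C[C@@H](CC(=O)O)CC(=O)O1)=C\c1coc(C)n1 | target

**Totals**
Total step count: 19. Longest linear sequence: 10 steps (1, 2, 3, 5, 6, 7, 8, 9, 18, 19).

**Steps most likely to fail**

Step 18. The facial selectivity of the oxidative cyclization may be low, because the ligand has to overrule the 1,3-anti bias of the β-silyloxy aldehyde and only moderate ligand control is known for enynes; this would give C7 epimers. The fallback sets out from 18 and 31 and returns at 32. The coupling is run with achiral tricyclopentylphosphine (Ni(cod)2, Et3B, EtOAc, rt), the most regioselective ligand for enynes, which should give 32 together with its (7S)-epimer F1. The unseparated alcohols are oxidised (Dess–Martin periodinane, NaHCO3, CH2Cl2, or MnO2) to the single dienone F2. Reagent-controlled Corey–Bakshi–Shibata reduction ((S)-2-methyl-CBS-oxazaborolidine, catecholborane, toluene, −78 °C, the alkenyl group acting as the large substituent) should then return (7R)-configured 32, so that C–C bond formation and the C7 configuration are decoupled.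

Step 17. The two diastereotopic ester arms may not be discriminated well enough at equilibrium, leaving the trans-lactone as a persistent component. The fallback sets out from 30 and returns at 31, and replaces thermodynamic arm selection by reagent-controlled anhydride desymmetrization. The hydroxyl of 30 is protected (4-methoxybenzyl trichloroacetimidate, cat. La(OTf)3, PhMe, 0 °C) to give the 4-methoxybenzyl ether F3. Both silylethyl esters are cleaved (TBAF, THF) to the diacid F4, which is closed (Ac2O, 60 °C) to the cyclic anhydride F5. Alcoholysis with 2-(trimethylsilyl)ethanol under a modified cinchona alkaloid catalyst ((DHQD)2AQN or its pseudo-enantiomer, whichever opens the required carbonyl; Et2O, −20 °C) should give the hemiester F6. Removal of the benzyl ether (DDQ, CH2Cl2/pH 7 buffer) gives the hydroxy acid F7, and irreversible carbodiimide lactonization onto the free acid arm (EDC·HCl, DMAP, CH2Cl2) gives 31.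

Step 19. Naked fluoride may open or translactonize the oxanone and degrade the allylic triol before the silylethyl ester is fully cleaved. The fallback sets out from 31 and returns at 33, and changes the ester protecting group so that the last step uses only buffered HF. The silylethyl ester of 31 is cleaved (TBAF, THF, 0 °C, mildly acidic work-up) to the lactone acid F8, which is converted (i-Pr3SiCl, imidazole, DMF) into the triisopropylsilyl ester F9. Coupling of F9 with 18 under the conditions of step 18 should give the coupled silyl ester F10, and HF·pyridine/pyridine in THF at 0 °C should remove the two triethylsilyl ethers and the silyl ester to give 33.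

**Further compounds**
F1 | step 18 | (7S)-epimer of 32 | CC(/C=C/C=C(\C)[C@H](O[Si](CC)(CC)CC)[C@@H](C)[C@@H](O[Si](CC)(CC)CC)C[C@H](O)/C(C)=C/C=C/[C@@H](C)[C@H]1C[C@@H](CC(=O)OCC[Si](C)(C)C)CC(=O)O1)=C\c1coc(C)n1
F2 | step 18 | 7-oxo analogue of 32 (dienone) | CC(/C=C/C=C(\C)[C@H](O[Si](CC)(CC)CC)[C@@H](C)[C@@H](O[Si](CC)(CC)CC)CC(=O)/C(C)=C/C=C/[C@@H](C)[C@H]1C[C@@H](CC(=O)OCC[Si](C)(C)C)CC(=O)O1)=C\c1coc(C)n1
F3 | step 17 | bis[2-(trimethylsilyl)ethyl] 3-[(2R,3R,4E)-2-[(4-methoxyphenyl)methoxy]-3-methyloct-4-en-6-yn-1-yl]pentanedioate | CC#C/C=C/[C@@H](C)[C@H](OCc1ccc(OC)cc1)CC(CC(=O)OCC[Si](C)(C)C)CC(=O)OCC[Si](C)(C)C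
F4 | step 17 | 3-[(2R,3R,4E)-2-[(4-methoxyphenyl)methoxy]-3-methyloct-4-en-6-yn-1-yl]pentanedioic acid | CC#C/C=C/[C@@H](C)[C@H](OCc1ccc(OC)cc1)CC(CC(=O)O)CC(=O)O
F5 | step 17 | 4-[(2R,3R,4E)-2-[(4-methoxyphenyl)methoxy]-3-methyloct-4-en-6-yn-1-yl]oxane-2,6-dione | CC#C/C=C/[C@@H](C)[C@H](OCc1ccc(OC)cc1)CC1CC(=O)OC(=O)C1
F6 | step 17 | (3R)-3-[(2R,3R,4E)-2-[(4-methoxyphenyl)methoxy]-3-methyloct-4-en-6-yn-1-yl]-5-oxo-5-[2-(trimethylsilyl)ethoxy]pentanoic acid | CC#C/C=C/[C@@H](C)[C@H](OCc1ccc(OC)cc1)C[C@@H](CC(=O)OCC[Si](C)(C)C)CC(=O)O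
F7 | step 17 | (3R)-3-[(2R,3R,4E)-2-hydroxy-3-methyloct-4-en-6-yn-1-yl]-5-oxo-5-[2-(trimethylsilyl)ethoxy]pentanoic acid | CC#C/C=C/[C@@H](C)[C@H](O)C[C@@H](CC(=O)OCC[Si](C)(C)C)CC(=O)O
F8 | step 19 | 2-[(2R,4S)-2-[(2R,3E)-hept-3-en-5-yn-2-yl]-6-oxooxan-4-yl]acetic acid | CC#C/C=C/[C@@H](C)[C@H]1C[C@@H](CC(=O)O)CC(=O)O1
F9 | step 19 | triisopropylsilyl ester of F8 | CC#C/C=C/[C@@H](C)[C@H]1C[C@@H](CC(=O)O[Si](C(C)C)(C(C)C)C(C)C)CC(=O)O1
F10 | step 19 | triisopropylsilyl ester analogue of 32 | CC(/C=C/C=C(\C)[C@H](O[Si](CC)(CC)CC)[C@@H](C)[C@@H](O[Si](CC)(CC)CC)C[C@@H](O)/C(C)=C/C=C/[C@@H](C)[C@H]1C[C@@H](CC(=O)O[Si](C(C)C)(C(C)C)C(C)C)CC(=O)O1)=C\c1coc(C)n1
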